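All runs were generated by integration for an exercise, noise included.

Epsilon held half the substrate of delta under the same reagent charge, yet at 2.00 min target read 9.3% in epsilon against 8.4% in delta, a gap smaller than the scatter of 1 percentage point. The flask asked about repeats the delta recipe.

| flask | substrate | reagent | remark | time |
|---|---|---|---|---|
| delta | 0.10 M | 0.20 M (fed, over 4.0 min) | the very flask that is asked about, followed so far; the fed solution adds 0.10 times the starting volume |  |
| epsilon | 0.050 M | 0.20 M (fed, over 4.0 min) | run made earlier; the fed solution adds 0.10 times the starting volume |  |
| flask | 0.10 M | 0.200 M (fed, over 4.0 min) | the fed solution adds 0.10 times the starting volume | 2.0 h |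

- delta (time / min: target / %, substrate / %): 0.833: 1.4, 44.2; 2.00: 8.4, 11.3; 4.00: 8.5, 0; 8.00: 5.6, 1.5; 15.0: 2.5, 0; 40.0: 0.4, 1.2
- epsilon (time / min: target / %, substrate / %): 0.833: 3.1, 42.9; 2.00: 9.3, 9.6; 4.00: 9.0, 0.4; 10.0: 4.4, 0.6; 20.0: 2.1, 0; 50.0: 0, 1.6

(each reading ± 1 percentage point)

- the best time, 2.0 h at the latest, for target
- the amount of target, in percent of the substrate charged, at that time
- earliest time at which at least nineteen twentieths of that best amount are there, in min
- latest time at which they still are

- charges are per starting volume, the dose included; the dosed solution carries all of it

I kept a ledger of the substrate, the limiting reagent in delta, which faced 2.00 equivalents of reagent. By 0.833 min delta had lost 55.8% of its substrate, while the feed had brought reagent equal to 41.6% of the substrate charge. If one reagent takes one substrate, the loss was greater than the dose, so my first entry was a loss that needs no reagent. Target held 1.4% at that time. By 4.00 min substrate read 0% and target 8.5%, which left 91.5% of the charge in something I could not read.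

Target later fell, to 0.4% at 40.0 min in delta, so its entry was a loan. What stayed nearly constant was the plateau at 2.00 min and 4.00 min in both runs. The mean of those readings, 8.80%, I froze as the plateau share: the part of the substrate charged that stood as target at this reagent charge, in delta and epsilon alike. I supposed that this share follows the reagent charge in proportion, since in delta target read less at 0.833 min than at 2.00 min, while the reagent was still coming in. For the flask I committed to a best near that share, between 2.00 min and 4.00 min.

The forecast put the best at 9.2% at 0.05 h, with the window from 2.1 min to 0.067 h, and said “Nothing suggests a late rise”. The flask gave 8.67% at 0.0569 h, and the window asked for opened at 2.60 min and shut at 0.0746 h.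

    substrate + reagent → target (k = 0.0480 M⁻¹ s⁻¹)
    substrate → side product (k = 0.0160 s⁻¹)
    reagent + target → over-reaction product (k = 0.0100 M⁻¹ s⁻¹)

At 0.0104 h the flask's substrate went to side product at 11 times the rate at which it went to target. At the end of the feed, 0.0667 h, the flask's ledger stood at side product 89.1%, target 8.52%, over-reaction product 1.57% and substrate 0.785%.

The neighbour flask, charged with 0.080 M of reagent, holds 0.400 of the recipe's reagent charge, so the plateau share gives 3.52% there. Its computed best is 4.29%, more than the proportion gave.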